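**Retrosynthetic overview**

- Target 10 is (3R,5S)-1-(4-hydroxy-3-methoxyphenyl)tetradecane-3,5-diol. The strategy rests on its C3(OH)–C4H2–C5(OH)–C6H2–C7 segment, a syn-1,3-diol that equals two acetaldehyde units stacked on the carbonyl carbon (C3) of an arylpropanal.
- C7–C8 is traced back to the C7=C8 alkene 9 (hydrogenation), and 9 to a Wittig reaction of lactol 6 with the heptylidene ylide 8 (C8–C14) made from salt 7.
- Key disconnection: C3–C4 and C5–C6 by an aldolase (DERA) tandem aldol of aldehyde 2 with two molecules of acetaldehyde 3; the resulting 5-hydroxy aldehyde closes through O3 and C7 to the oxane ring of lactol 6.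
- Aldehyde 2 comes from commercial coniferaldehyde 1 by hydrogenation of the C=C bond.
- Ring order: the guaiacyl ring is bought; the oxane (O3, C3–C7) is the only ring formed (step 2) and is opened again in step 3.

Key step: step 2

Remark: locants C1–C14 follow the target chain from the benzylic CH2 (C1) to the terminal methyl (C14); an acetaldehyde-tolerant DERA variant that accepts 2 is assumed to be obtainable by screening.

**Route**

Step 1
Reactants: 1 coniferaldehyde [(E)-3-(4-hydroxy-3-methoxyphenyl)prop-2-enal]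
Product: 2 3-(4-hydroxy-3-methoxyphenyl)propanal
Conditions: H2 (1 atm), 5% Pd/C, EtOAc, rt, stopped after uptake of 1 equiv H2; used fresh
Reagents that add atoms: none
Why: Heterogeneous catalytic hydrogenation; palladium should reduce the conjugated C=C of a cinnamaldehyde much faster than the aliphatic C=O that results, and the phenol, the methyl ether and the arene are inert in EtOAc at 1 atm.

Step 2
Reactants: 2 3-(4-hydroxy-3-methoxyphenyl)propanal; 3 acetaldehyde (two molecules enter the product)
Product: 6 (4R,6R)-6-[2-(4-hydroxy-3-methoxyphenyl)ethyl]oxane-2,4-diol (anomer mixture), via mono-aldol aldehyde 4 (not isolated), via open-chain dihydroxy aldehyde 5 (not isolated)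
Conditions: DERA (acetaldehyde-tolerant variant, chosen by screening to deliver the 4R,6R lactol), 0.1 M triethanolamine buffer pH 7.5, 10–15% v/v DMSO, 2 (50 mM), acetaldehyde (2.5 equiv, slow feed), 25 °C, N2; acetone precipitation, EtOAc extraction
Reagents that add atoms: none
Why: Proposed new method: the active-site lysine of DERA forms an enamine with acetaldehyde that adds to the carbonyl of 2 (C3–C4 bond) to release 4, and 4 is then the acceptor for a second enamine addition (C5–C6 bond) that gives 5; the closest known reaction type is the DERA sequential double aldol of acetaldehyde onto chloroacetaldehyde or 3-azidopropanal, which gives 6-substituted 2,4-dideoxy lactols, and the new element is the bulky, lipophilic arylpropanal acceptor, for which a screened variant and DMSO cosolvent are assumed. The one ring closes by 6-exo-trig addition of the C3 hydroxyl to the C7 aldehyde of 5, and this hemiacetal removes the free aldehyde, pulls both reversible aldol steps forward and stops a third addition. Both carbinol centres are set by the enzyme, whose enamine has to attack the face of each acceptor carbonyl that gives 3R in 4 and 3R,5R in 5 and so the 4R,6R lactol that carries the 3R,5S syn pattern of the target (the C5 descriptor changes only because the CIP ranks change once C7 is extended); the anomeric centre forms as a mixture and is lost in step 3. The step needs 2 to beat acetaldehyde as the first acceptor, which the unhindered α-CH2 aldehyde of 2, its phenol-aided solubility and the slow acetaldehyde feed should secure, and it needs a stop after two additions, which the 1,5-relation of O3 and C7 secures because it exists only after the second addition.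

Step 3
Reactants: 6 (4R,6R)-6-[2-(4-hydroxy-3-methoxyphenyl)ethyl]oxane-2,4-diol; 7 heptyltriphenylphosphonium bromide
Product: 9 (3R,5S,7Z)-1-(4-hydroxy-3-methoxyphenyl)tetradec-7-ene-3,5-diol, via heptylidenetriphenylphosphorane 8 (not isolated)
Conditions: 7 (5.0 equiv), NaHMDS (4.8 equiv), THF, 0 °C, 30 min; then 6 in THF, −78 °C → rt; aq. NH4Cl
Reagents that add atoms: none
Why: Wittig olefination of a lactol; the lactol alkoxide is in equilibrium with the ring-opened aldehyde (the form 5), which the non-stabilised ylide should trap to give mainly the Z alkene, the excess ylide covering the acidic phenol and hydroxyls, while the two carbinol centres are not α to the carbonyl and cannot epimerise.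

Step 4
Reactants: 9 (3R,5S,7Z)-1-(4-hydroxy-3-methoxyphenyl)tetradec-7-ene-3,5-diol
Product: 10 (3R,5S)-1-(4-hydroxy-3-methoxyphenyl)tetradecane-3,5-diol
Conditions: H2 (1 atm), 10% Pd/C, EtOAc, rt
Reagents that add atoms: none
Why: Heterogeneous hydrogenation of an isolated disubstituted alkene; there is no benzylic or allylic C–O bond to cleave, the alkene geometry becomes irrelevant, and both stereocentres are spectators.

**Compound list**

1 | coniferaldehyde, (E)-3-(4-hydroxy-3-methoxyphenyl)prop-2-enal | O=C/C=C/c1ccc(O)c(OC)c1 | starting material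
2 | 3-(4-hydroxy-3-methoxyphenyl)propanal | O=CCCc1ccc(O)c(OC)c1 | intermediate
3 | acetaldehyde | CC=O | starting material
4 | (3R)-3-hydroxy-5-(4-hydroxy-3-methoxyphenyl)pentanal (mono-aldol aldehyde, not isolated) | O=CC[C@H](O)CCc1ccc(O)c(OC)c1 | intermediate
5 | (3R,5R)-3,5-dihydroxy-7-(4-hydroxy-3-methoxyphenyl)heptanal (open-chain dihydroxy aldehyde, not isolated) | O=CC[C@H](O)C[C@H](O)CCc1ccc(O)c(OC)c1 | intermediate
6 | (4R,6R)-6-[2-(4-hydroxy-3-methoxyphenyl)ethyl]oxane-2,4-diol (anomer mixture) | OC1C[C@H](O)C[C@@H](CCc2ccc(O)c(OC)c2)O1 | intermediate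
7 | heptyltriphenylphosphonium bromide | CCCCCCC[P+](c1ccccc1)(c1ccccc1)c1ccccc1.[Br-] | starting material
8 | heptylidenetriphenylphosphorane (not isolated) | CCCCCCC=P(c1ccccc1)(c1ccccc1)c1ccccc1 | intermediate
9 | (3R,5S,7Z)-1-(4-hydroxy-3-methoxyphenyl)tetradec-7-ene-3,5-diol | CCCCCC/C=C\C[C@H](O)C[C@H](O)CCc1ccc(O)c(OC)c1 | intermediate
10 | (3R,5S)-1-(4-hydroxy-3-methoxyphenyl)tetradecane-3,5-diol | CCCCCCCCC[C@H](O)C[C@H](O)CCc1ccc(O)c(OC)c1 | target

**Totals**

Total step count: 4. Longest linear sequence: 4 steps (1 → 2 → 6 → 9 → 10).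

**Steps most likely to fail**

1. Step 2 (proposed new method). What may go wrong: the bulky arylpropanal may bind poorly, so turnover is slow, acetaldehyde self-addition takes over, and the enzyme is gradually deactivated by acetaldehyde-derived crotonaldehyde. The fallback uses known chemistry, sets out from 2 and returns at 10.
   - The phenol of 2 is silylated (TBSCl, imidazole, DMF) to 3-[4-(tert-butyldimethylsilyloxy)-3-methoxyphenyl]propanal F1.
   - Brown allylation with B-allyldiisopinocampheylborane of the (+)-α-pinene series (from (−)-Ipc2BOMe and allylMgBr; Et2O, −78 °C; then NaOH/H2O2) should deliver allyl to the Si face and give (3R)-1-[4-(tert-butyldimethylsilyloxy)-3-methoxyphenyl]hex-5-en-3-ol F2.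
   - Boc2O/DMAP in MeCN gives tert-butyl (3R)-1-[4-(tert-butyldimethylsilyloxy)-3-methoxyphenyl]hex-5-en-3-yl carbonate F3.
   - Bartlett–Smith iodocarbonate cyclisation (IBr, toluene, −85 °C) should close the cis cyclic carbonate (4R,6R)-4-{2-[4-(tert-butyldimethylsilyloxy)-3-methoxyphenyl]ethyl}-6-(iodomethyl)-1,3-dioxan-2-one F4, which sets C5 syn to C3.
   - K2CO3 in MeOH converts it into the syn epoxy alcohol (2R)-4-[4-(tert-butyldimethylsilyloxy)-3-methoxyphenyl]-1-[(2R)-oxiran-2-yl]butan-2-ol F5.
   - Octylmagnesium bromide (3 equiv) with catalytic CuI (THF, −30 °C) opens the epoxide at its CH2 terminus (C6) to give (3R,5S)-1-[4-(tert-butyldimethylsilyloxy)-3-methoxyphenyl]tetradecane-3,5-diol F6.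
   - TBAF in THF then gives 10.

2. Step 3. What may go wrong: ring opening of the lactol alkoxide is slow, and the free β-oxido aldehyde can undergo retro-aldol cleavage or β-elimination before the ylide traps it; the sodium phenoxide may also precipitate and stall the reaction. The fallback sets out from 6 and returns at 9; it fixes the open-chain form and masks the diol before olefination.
   - 1,3-Propanedithiol with BF3·OEt2 (CH2Cl2, 0 °C) opens the lactol to (3R,5R)-6-(1,3-dithian-2-yl)-1-(4-hydroxy-3-methoxyphenyl)hexane-3,5-diol F7.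
   - 2,2-Dimethoxypropane with PPTS in acetone gives the syn acetonide 4-{2-[(4R,6R)-6-(1,3-dithian-2-ylmethyl)-2,2-dimethyl-1,3-dioxan-4-yl]ethyl}-2-methoxyphenol F8.
   - MeI and CaCO3 in aqueous MeCN (40 °C) unmask the aldehyde 2-{(4R,6R)-6-[2-(4-hydroxy-3-methoxyphenyl)ethyl]-2,2-dimethyl-1,3-dioxan-4-yl}acetaldehyde F9.
   - Wittig reaction with ylide 8 (2.2 equiv, one for the phenol; THF, −78 °C → rt) gives 4-{2-[(4R,6S)-2,2-dimethyl-6-[(2Z)-non-2-en-1-yl]-1,3-dioxan-4-yl]ethyl}-2-methoxyphenol F10.
   - AcOH/H2O/THF (40 °C) removes the acetonide and gives 9, which goes on through step 4.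

3. Step 1. What may go wrong: over-reduction of the new aliphatic aldehyde to the alcohol, or aldol self-condensation of 2 on the catalyst and on standing. The fallback sets out from 1 and returns at 2: iminium-catalysed transfer hydrogenation with Hantzsch ester (1.1 equiv) and dibenzylammonium trifluoroacetate (5 mol%) in THF at rt. This delivers hydride only to the β-carbon of the enal and cannot touch the C=O. The path makes no compound outside the list (none F0).

**Further compounds**

F1 | step 2 | 3-[4-(tert-butyldimethylsilyloxy)-3-methoxyphenyl]propanal | O=CCCc1ccc(O[Si](C)(C)C(C)(C)C)c(OC)c1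
F2 | step 2 | (3R)-1-[4-(tert-butyldimethylsilyloxy)-3-methoxyphenyl]hex-5-en-3-ol | C=CC[C@H](O)CCc1ccc(O[Si](C)(C)C(C)(C)C)c(OC)c1
F3 | step 2 | tert-butyl (3R)-1-[4-(tert-butyldimethylsilyloxy)-3-methoxyphenyl]hex-5-en-3-yl carbonate | C=CC[C@H](OC(=O)OC(C)(C)C)CCc1ccc(O[Si](C)(C)C(C)(C)C)c(OC)c1
F4 | step 2 | (4R,6R)-4-{2-[4-(tert-butyldimethylsilyloxy)-3-methoxyphenyl]ethyl}-6-(iodomethyl)-1,3-dioxan-2-one | IC[C@H]1C[C@@H](CCc2ccc(O[Si](C)(C)C(C)(C)C)c(OC)c2)OC(=O)O1
F5 | step 2 | (2R)-4-[4-(tert-butyldimethylsilyloxy)-3-methoxyphenyl]-1-[(2R)-oxiran-2-yl]butan-2-ol | C1O[C@@H]1C[C@H](O)CCc1ccc(O[Si](C)(C)C(C)(C)C)c(OC)c1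
F6 | step 2 | (3R,5S)-1-[4-(tert-butyldimethylsilyloxy)-3-methoxyphenyl]tetradecane-3,5-diol | CCCCCCCCC[C@H](O)C[C@H](O)CCc1ccc(O[Si](C)(C)C(C)(C)C)c(OC)c1
F7 | step 3 | (3R,5R)-6-(1,3-dithian-2-yl)-1-(4-hydroxy-3-methoxyphenyl)hexane-3,5-diol | C1CSC(SC1)C[C@H](O)C[C@H](O)CCc1ccc(O)c(OC)c1
F8 | step 3 | 4-{2-[(4R,6R)-6-(1,3-dithian-2-ylmethyl)-2,2-dimethyl-1,3-dioxan-4-yl]ethyl}-2-methoxyphenol | C1CSC(SC1)C[C@H]1C[C@@H](CCc2ccc(O)c(OC)c2)OC(C)(C)O1
F9 | step 3 | 2-{(4R,6R)-6-[2-(4-hydroxy-3-methoxyphenyl)ethyl]-2,2-dimethyl-1,3-dioxan-4-yl}acetaldehyde | O=CC[C@H]1C[C@@H](CCc2ccc(O)c(OC)c2)OC(C)(C)O1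
F10 | step 3 | 4-{2-[(4R,6S)-2,2-dimethyl-6-[(2Z)-non-2-en-1-yl]-1,3-dioxan-4-yl]ethyl}-2-methoxyphenol | CCCCCC/C=C\C[C@H]1C[C@@H](CCc2ccc(O)c(OC)c2)OC(C)(C)O1
F0 | step 1 | none | none
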